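**Retrosynthetic overview**

1. The route rests on ring A of unit 2 (the flavanone joined through its C6): C5, C6 and C7 carry O, O-aryl and O, C8 carries H, and O1–C2–C3–C4–C4a–C8a is a dihydropyran-4-one that one asymmetric step can deliver.
2. Key disconnection: bonds C4a–C5 and C8–C8a of unit 2, by [4+2] addition of a 2-aryloxy-1-methoxy-1,3-bis(silyloxy)diene to a 2-aryl-5-sulfinyl-dihydropyran-4-one, then loss of PhSOH and MeOH.
3. The hindered C6–O–C4' ether is made beforehand at an sp3 carbon (phenoxide on methyl 2-chloroacetoacetate); the phenol is 4-hydroxybenzaldehyde masked as a dioxolane, whose carbon later becomes C2 of unit 1.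
4. Ring order: ring C of unit 2 (asymmetric hetero-Diels–Alder), ring A of unit 2 (key step), ring C of unit 1 (second hetero-Diels–Alder on the unmasked aldehyde), ring A of unit 1 (same annulation with the parent diene); both rings B come from the benzaldehydes.
5. Protection: benzyl on O4' of unit 2, acetates on O5/O7 of unit 2 (installed without strong base, and deactivating ring A towards PhSCl); removed by hydrogenolysis and acid methanolysis.

Key step: step 8

Assumption: with BINOL/Ti(OiPr)4 the (S)-ligand is taken to direct the diene to the Si face of an aryl aldehyde and so to give the (S)-dihydropyranone; if the sense is opposite, (R)-BINOL is used in steps 1 and 11 and nothing else changes.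

**Route**

Step 1
Reactants: 1 4-(benzyloxy)benzaldehyde; 2 trans-1-methoxy-3-(trimethylsilyloxy)buta-1,3-diene
Product: 4 (S)-2-[4-(benzyloxy)phenyl]-2,3-dihydro-4H-pyran-4-one, via Mukaiyama aldol silyl ether 3 (not isolated)
Conditions: (S)-BINOL (20 mol%), Ti(OiPr)4 (10 mol%), 4 Å MS, Et2O, −20 °C; then CF3CO2H, CH2Cl2, 0 °C
Reagents that add atoms: none
Why: Catalytic asymmetric hetero-Diels–Alder reaction in its Mukaiyama aldol/acid cyclisation form; the chiral titanium BINOLate should expose the Si face of the aldehyde and set C2 as S, and CF3CO2H closes the ring with loss of methanol.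

Step 2
Reactants: 4 (S)-2-[4-(benzyloxy)phenyl]-2,3-dihydro-4H-pyran-4-one
Product: 6 (S)-2-[4-(benzyloxy)phenyl]-5-(phenylthio)-2,3-dihydro-4H-pyran-4-one, via chloro sulfide adduct 5 (not isolated)
Conditions: PhSCl (freshly distilled), CH2Cl2, −78 °C; then Et3N, −78 → 0 °C
Reagents that add atoms: benzenesulfenyl chloride, ClSc1ccccc1
Why: Sulfenyl chloride addition–dehydrochlorination (alpha-sulfenylation of an enone): sulfur attacks the nucleophilic alpha carbon C5 of the vinylogous ester, chloride adds at C6, and Et3N removes the acidic C5 hydrogen to restore the enone without touching C2.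

Step 3
Reactants: 6 (S)-2-[4-(benzyloxy)phenyl]-5-(phenylthio)-2,3-dihydro-4H-pyran-4-one
Product: 7 (S)-2-[4-(benzyloxy)phenyl]-5-(phenylsulfinyl)-2,3-dihydro-4H-pyran-4-one (both sulfur epimers)
Conditions: mCPBA (1.0 equiv), CH2Cl2, −78 °C
Reagents that add atoms: 3-chloroperoxybenzoic acid, O=C(OO)c1cccc(Cl)c1
Why: Chemoselective sulfide-to-sulfoxide oxidation with one equivalent of peracid; sulfur is far more nucleophilic than the acceptor-substituted alkene, and its configuration is irrelevant because the group is expelled in step 8.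

Step 4
Reactants: 8 4-hydroxybenzaldehyde
Product: 9 4-(1,3-dioxolan-2-yl)phenol
Conditions: HOCH2CH2OH, TsOH (cat.), PhMe, reflux (Dean–Stark)
Reagents that add atoms: ethylene glycol, OCCO
Why: Acid-catalysed acetalisation with azeotropic removal of water masks the aldehyde so that it survives the amide base and silylating agents of steps 6 and 7.

Step 5
Reactants: 9 4-(1,3-dioxolan-2-yl)phenol; 10 methyl 2-chloroacetoacetate
Product: 11 methyl 2-[4-(1,3-dioxolan-2-yl)phenoxy]-3-oxobutanoate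
Conditions: K2CO3, acetone, reflux
Reagents that add atoms: none
Why: Williamson-type SN2 displacement of the doubly activated secondary chloride by the phenoxide, the standard entry to 2-aryloxyacetoacetates, makes the future C6–O–C4' ether before ring A exists.

Step 6
Reactants: 11 methyl 2-[4-(1,3-dioxolan-2-yl)phenoxy]-3-oxobutanoate
Product: 12 methyl 2-[4-(1,3-dioxolan-2-yl)phenoxy]-3-(trimethylsilyloxy)but-2-enoate
Conditions: Me3SiCl, Et3N, PhMe, rt
Reagents that add atoms: chlorotrimethylsilane, C[Si](C)(C)Cl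
Why: Soft enolisation and O-silylation of the beta-keto ester (silyl enol ether formation) under non-acidic conditions that leave the dioxolane intact.

Step 7
Reactants: 12 methyl 2-[4-(1,3-dioxolan-2-yl)phenoxy]-3-(trimethylsilyloxy)but-2-enoate
Product: 13 2-[4-(1,3-dioxolan-2-yl)phenoxy]-1-methoxy-1,3-bis(trimethylsilyloxy)buta-1,3-diene
Conditions: LiN(iPr)2, THF, −78 °C; then Me3SiCl, −78 °C → rt; used crude
Reagents that add atoms: chlorotrimethylsilane, C[Si](C)(C)Cl
Why: Gamma-deprotonation of the beta-silyloxy enoate and O-silylation of the extended enolate (silyl ketene acetal formation) is the standard two-stage route to 1,3-bis(silyloxy)dienes of 2-substituted acetoacetates.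

Step 8
Reactants: 7 (S)-2-[4-(benzyloxy)phenyl]-5-(phenylsulfinyl)-2,3-dihydro-4H-pyran-4-one; 13 2-[4-(1,3-dioxolan-2-yl)phenoxy]-1-methoxy-1,3-bis(trimethylsilyloxy)buta-1,3-diene
Product: 17 (S)-2-[4-(benzyloxy)phenyl]-6-[4-(1,3-dioxolan-2-yl)phenoxy]-5,7-dihydroxychroman-4-one, via sulfinyl cycloadduct 14 (not isolated), via methoxy dihydroarene 15 (not isolated), via bis-silyl ether 16 (not isolated)
Conditions: 13 (2 equiv), PhMe, rt → 70 °C; then THF, sat. aq. NH4Cl, rt
Reagents that add atoms: none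
Why: Proposed new method: the polarised diene 13 should add across the C5=C6 bond of 7 in an asynchronous [4+2] cycloaddition, its CH2 terminus bonding to C6 (the future C8a) and its ketene acetal carbon to the sulfinyl-bearing C5 (the future C4a); in adduct 14 the sulfinyl group and the C8a hydrogen are cis, so thermal syn elimination of benzenesulfenic acid gives 15, 1,4-loss of methanol aromatises ring A to 16, and the work-up cleaves the two aryl silyl ethers. The closest known reactions are the cycloaddition–elimination–aromatisation sequences of 1,1,3-trioxygenated dienes with sulfinyl or halo quinones and the Diels–Alder reactions of 3-sulfinylchromones; a monocyclic 5-sulfinyl-dihydropyran-4-one has not been used as the 2π partner of such a diene. Ring A is closed as a six-membered carbocycle in the [4+2] mode (bonds C8–C8a and C4a–C5) or, if the addition is stepwise, by Mukaiyama–Michael addition followed by 6-exo-trig acylation of the alpha-sulfinyl enol silane. No stereocentre is kept from this step, since C4a, C5, C8a and sulfur are erased by the two eliminations, and C2 is never deprotonated under the neutral thermal conditions and stays S. The step needs regiochemistry (aryloxy at C6, not C8), secured by pairing the nucleophilic CH2 terminus of the diene with C6 of the enone, the carbon beta to the ketone. It also needs syn elimination to win over beta-elimination of O1, which is why neither Lewis acid nor base is present.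

Step 9
Reactants: 17 (S)-2-[4-(benzyloxy)phenyl]-6-[4-(1,3-dioxolan-2-yl)phenoxy]-5,7-dihydroxychroman-4-one
Product: 18 (S)-5,7-diacetoxy-2-[4-(benzyloxy)phenyl]-6-[4-(1,3-dioxolan-2-yl)phenoxy]chroman-4-one
Conditions: Ac2O, pyridine, DMAP (cat.), CH2Cl2, 0 °C → rt
Reagents that add atoms: acetic anhydride, CC(=O)OC(C)=O
Why: DMAP-catalysed acetylation caps both phenols without the strong base that opens flavanones to chalcones, and the acetates deactivate ring A towards the electrophilic sulfur reagent of step 12 and keep the phenols off the titanium catalyst of step 11.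

Step 10
Reactants: 18 (S)-5,7-diacetoxy-2-[4-(benzyloxy)phenyl]-6-[4-(1,3-dioxolan-2-yl)phenoxy]chroman-4-one
Product: 19 (S)-5,7-diacetoxy-2-[4-(benzyloxy)phenyl]-6-(4-formylphenoxy)chroman-4-one
Conditions: PPTS, acetone/H2O, 50 °C
Reagents that add atoms: water, O
Why: Mild acid-catalysed acetal hydrolysis; the electron-rich aryl dioxolane should cleave under conditions that leave aryl acetates, the benzyl ether and the flavanone untouched.

Step 11
Reactants: 19 (S)-5,7-diacetoxy-2-[4-(benzyloxy)phenyl]-6-(4-formylphenoxy)chroman-4-one; 2 trans-1-methoxy-3-(trimethylsilyloxy)buta-1,3-diene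
Product: 21 (S)-5,7-diacetoxy-2-[4-(benzyloxy)phenyl]-6-{4-[(S)-4-oxo-3,4-dihydro-2H-pyran-2-yl]phenoxy}chroman-4-one, via Mukaiyama aldol silyl ether 20 (not isolated)
Conditions: (S)-BINOL (40 mol%), Ti(OiPr)4 (20 mol%), 4 Å MS, CH2Cl2/Et2O, −20 °C; then CF3CO2H, CH2Cl2, 0 °C
Reagents that add atoms: none
Why: The same catalyst-controlled asymmetric hetero-Diels–Alder reaction (Mukaiyama aldol/cyclisation) as in step 1; the chiral titanium BINOLate should override the remote stereocentre and set C2 of unit 1 as S by Si-face attack on the aldehyde, the aryl ketone being far less reactive.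

Step 12
Reactants: 21 (S)-5,7-diacetoxy-2-[4-(benzyloxy)phenyl]-6-{4-[(S)-4-oxo-3,4-dihydro-2H-pyran-2-yl]phenoxy}chroman-4-one
Product: 23 (S)-5,7-diacetoxy-2-[4-(benzyloxy)phenyl]-6-{4-[(S)-4-oxo-5-(phenylthio)-3,4-dihydro-2H-pyran-2-yl]phenoxy}chroman-4-one, via chloro sulfide adduct 22 (not isolated)
Conditions: PhSCl (1.05 equiv), CH2Cl2, −78 °C; then Et3N, −78 → 0 °C
Reagents that add atoms: benzenesulfenyl chloride, ClSc1ccccc1
Why: Sulfenyl chloride addition–dehydrochlorination as in step 2; the enol ether carbon of the vinylogous ester should be the only site nucleophilic enough at −78 °C, because ring A of unit 2 is deactivated by its two acetates and the other rings are simple aryl ethers.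

Step 13
Reactants: 23 (S)-5,7-diacetoxy-2-[4-(benzyloxy)phenyl]-6-{4-[(S)-4-oxo-5-(phenylthio)-3,4-dihydro-2H-pyran-2-yl]phenoxy}chroman-4-one
Product: 24 (S)-5,7-diacetoxy-2-[4-(benzyloxy)phenyl]-6-{4-[(S)-4-oxo-5-(phenylsulfinyl)-3,4-dihydro-2H-pyran-2-yl]phenoxy}chroman-4-one (both sulfur epimers)
Conditions: mCPBA (1.0 equiv), CH2Cl2, −78 °C
Reagents that add atoms: 3-chloroperoxybenzoic acid, O=C(OO)c1cccc(Cl)c1
Why: Chemoselective sulfide-to-sulfoxide oxidation as in step 3; Baeyer–Villiger oxidation of the aryl ketones is far slower than sulfur oxidation at this temperature.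

Step 14
Reactants: 25 methyl acetoacetate
Product: 26 methyl 3-(trimethylsilyloxy)but-2-enoate
Conditions: Me3SiCl, Et3N, PhMe, rt
Reagents that add atoms: chlorotrimethylsilane, C[Si](C)(C)Cl
Why: Silyl enol ether formation from the beta-keto ester by soft enolisation, a standard preparation.

Step 15
Reactants: 26 methyl 3-(trimethylsilyloxy)but-2-enoate
Product: 27 1-methoxy-1,3-bis(trimethylsilyloxy)buta-1,3-diene
Conditions: LiN(iPr)2, THF, −78 °C; then Me3SiCl, −78 °C → rt
Reagents that add atoms: chlorotrimethylsilane, C[Si](C)(C)Cl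
Why: Gamma-deprotonation and O-silylation of the extended enolate (silyl ketene acetal formation) gives the parent 1,3-bis(silyloxy)diene by the standard procedure.

Step 16
Reactants: 24 (S)-5,7-diacetoxy-2-[4-(benzyloxy)phenyl]-6-{4-[(S)-4-oxo-5-(phenylsulfinyl)-3,4-dihydro-2H-pyran-2-yl]phenoxy}chroman-4-one; 27 1-methoxy-1,3-bis(trimethylsilyloxy)buta-1,3-diene
Product: 31 (2S)-5,7-diacetoxy-2-[4-(benzyloxy)phenyl]-6-{4-[(2S)-5,7-dihydroxy-4-oxochroman-2-yl]phenoxy}chroman-4-one, via sulfinyl cycloadduct 28 (not isolated), via methoxy dihydroarene 29 (not isolated), via bis-silyl ether 30 (not isolated)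
Conditions: 27 (2 equiv), PhMe, rt → 70 °C; then THF, sat. aq. NH4Cl, rt
Reagents that add atoms: none
Why: Proposed new method: the same [4+2] addition as in step 8, with the CH2 terminus of the unhindered parent diene bonding to C6 of the sulfinyl pyranone and the ketene acetal carbon to C5, then syn loss of PhSOH and 1,4-loss of MeOH, should build the 5,7-dihydroxy ring A of unit 1 without touching either C2; the closest known type is the cycloaddition–aromatisation of 1,1,3-trioxygenated dienes with sulfinyl quinones and 3-sulfinylchromones.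

Step 17
Reactants: 31 (2S)-5,7-diacetoxy-2-[4-(benzyloxy)phenyl]-6-{4-[(2S)-5,7-dihydroxy-4-oxochroman-2-yl]phenoxy}chroman-4-one
Product: 32 (2S)-5,7-diacetoxy-2-(4-hydroxyphenyl)-6-{4-[(2S)-5,7-dihydroxy-4-oxochroman-2-yl]phenoxy}chroman-4-one
Conditions: H2 (1 atm), Pd/C, EtOAc, rt
Reagents that add atoms: none
Why: Catalytic hydrogenolysis of the benzyl aryl ether under neutral conditions at ambient pressure, where aryl acetates, the diaryl ether and the flavanone carbonyls should be inert.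

Step 18
Reactants: 32 (2S)-5,7-diacetoxy-2-(4-hydroxyphenyl)-6-{4-[(2S)-5,7-dihydroxy-4-oxochroman-2-yl]phenoxy}chroman-4-one
Product: 33 (2S)-5,7-dihydroxy-2-(4-hydroxyphenyl)-6-{4-[(2S)-5,7-dihydroxy-4-oxochroman-2-yl]phenoxy}chroman-4-one (CNP0184214.1)
Conditions: HCl in MeOH, 0 °C → rt
Reagents that add atoms: none
Why: Acid-catalysed transesterification (methanolysis) of the two aryl acetates, chosen over base because flavanones with a free 4'-hydroxyl racemise at C2 by ring opening in basic media.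

**Compound list**

1 | 4-(benzyloxy)benzaldehyde | O=Cc1ccc(OCc2ccccc2)cc1 | starting material
2 | trans-1-methoxy-3-(trimethylsilyloxy)buta-1,3-diene | CO/C=C/C(=C)O[Si](C)(C)C | starting material
3 | (S,E)-5-[4-(benzyloxy)phenyl]-1-methoxy-5-(trimethylsilyloxy)pent-1-en-3-one | CO/C=C/C(=O)C[C@@H](c1ccc(OCc2ccccc2)cc1)O[Si](C)(C)C | intermediate
4 | (S)-2-[4-(benzyloxy)phenyl]-2,3-dihydro-4H-pyran-4-one | O=C1C[C@@H](c2ccc(OCc3ccccc3)cc2)OC=C1 | intermediate
5 | (2S)-2-[4-(benzyloxy)phenyl]-6-chloro-5-(phenylthio)tetrahydropyran-4-one (diastereomers at C5 and C6) | O=C1C[C@@H](c2ccc(OCc3ccccc3)cc2)OC(Cl)C1Sc1ccccc1 | intermediate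
6 | (S)-2-[4-(benzyloxy)phenyl]-5-(phenylthio)-2,3-dihydro-4H-pyran-4-one | O=C1C[C@@H](c2ccc(OCc3ccccc3)cc2)OC=C1Sc1ccccc1 | intermediate
7 | (S)-2-[4-(benzyloxy)phenyl]-5-(phenylsulfinyl)-2,3-dihydro-4H-pyran-4-one (both sulfur epimers) | O=C1C[C@@H](c2ccc(OCc3ccccc3)cc2)OC=C1S(=O)c1ccccc1 | intermediate
8 | 4-hydroxybenzaldehyde | O=Cc1ccc(O)cc1 | starting material
9 | 4-(1,3-dioxolan-2-yl)phenol | Oc1ccc(C2OCCO2)cc1 | intermediate
10 | methyl 2-chloroacetoacetate | COC(=O)C(Cl)C(C)=O | starting material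
11 | methyl 2-[4-(1,3-dioxolan-2-yl)phenoxy]-3-oxobutanoate | COC(=O)C(Oc1ccc(C2OCCO2)cc1)C(C)=O | intermediate
12 | methyl 2-[4-(1,3-dioxolan-2-yl)phenoxy]-3-(trimethylsilyloxy)but-2-enoate (either geometry) | COC(=O)C(Oc1ccc(C2OCCO2)cc1)=C(C)O[Si](C)(C)C | intermediate
13 | 2-[4-(1,3-dioxolan-2-yl)phenoxy]-1-methoxy-1,3-bis(trimethylsilyloxy)buta-1,3-diene (either ketene acetal geometry) | C=C(O[Si](C)(C)C)C(Oc1ccc(C2OCCO2)cc1)=C(OC)O[Si](C)(C)C | intermediate
14 | cycloadduct of 7 and 13: (2S)-2-[4-(benzyloxy)phenyl]-6-[4-(1,3-dioxolan-2-yl)phenoxy]-5-methoxy-4a-(phenylsulfinyl)-5,7-bis(trimethylsilyloxy)-2,3,4a,5,8,8a-hexahydrochromen-4-one (cis ring fusion; C4a, C5, C8a and sulfur not assigned) | O=C1C[C@@H](c2ccc(OCc3ccccc3)cc2)OC2CC(O[Si](C)(C)C)=C(Oc3ccc(C4OCCO4)cc3)C(OC)(O[Si](C)(C)C)C12S(=O)c1ccccc1 | intermediate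
15 | (2S)-2-[4-(benzyloxy)phenyl]-6-[4-(1,3-dioxolan-2-yl)phenoxy]-5-methoxy-5,7-bis(trimethylsilyloxy)-2,3,5,8-tetrahydrochromen-4-one (C5 not assigned) | O=C1C[C@@H](c2ccc(OCc3ccccc3)cc2)OC2=C1C(OC)(O[Si](C)(C)C)C(Oc1ccc(C3OCCO3)cc1)=C(O[Si](C)(C)C)C2 | intermediate
16 | (S)-2-[4-(benzyloxy)phenyl]-6-[4-(1,3-dioxolan-2-yl)phenoxy]-5,7-bis(trimethylsilyloxy)chroman-4-one | O=C1C[C@@H](c2ccc(OCc3ccccc3)cc2)Oc2cc(O[Si](C)(C)C)c(Oc3ccc(C4OCCO4)cc3)c(O[Si](C)(C)C)c21 | intermediate
17 | (S)-2-[4-(benzyloxy)phenyl]-6-[4-(1,3-dioxolan-2-yl)phenoxy]-5,7-dihydroxychroman-4-one | O=C1C[C@@H](c2ccc(OCc3ccccc3)cc2)Oc2cc(O)c(Oc3ccc(C4OCCO4)cc3)c(O)c21 | intermediate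
18 | (S)-5,7-diacetoxy-2-[4-(benzyloxy)phenyl]-6-[4-(1,3-dioxolan-2-yl)phenoxy]chroman-4-one | O=C1C[C@@H](c2ccc(OCc3ccccc3)cc2)Oc2cc(OC(C)=O)c(Oc3ccc(C4OCCO4)cc3)c(OC(C)=O)c21 | intermediate
19 | (S)-5,7-diacetoxy-2-[4-(benzyloxy)phenyl]-6-(4-formylphenoxy)chroman-4-one | O=C1C[C@@H](c2ccc(OCc3ccccc3)cc2)Oc2cc(OC(C)=O)c(Oc3ccc(C=O)cc3)c(OC(C)=O)c21 | intermediate
20 | Mukaiyama aldol silyl ether of 19: (S)-5,7-diacetoxy-2-[4-(benzyloxy)phenyl]-6-{4-[(S,E)-5-methoxy-3-oxo-1-(trimethylsilyloxy)pent-4-enyl]phenoxy}chroman-4-one | CO/C=C/C(=O)C[C@@H](c1ccc(Oc2c(OC(C)=O)cc3c(c2OC(C)=O)C(=O)C[C@@H](c2ccc(OCc4ccccc4)cc2)O3)cc1)O[Si](C)(C)C | intermediate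
21 | (S)-5,7-diacetoxy-2-[4-(benzyloxy)phenyl]-6-{4-[(S)-4-oxo-3,4-dihydro-2H-pyran-2-yl]phenoxy}chroman-4-one | O=C1C[C@@H](c2ccc(Oc3c(OC(C)=O)cc4c(c3OC(C)=O)C(=O)C[C@@H](c3ccc(OCc5ccccc5)cc3)O4)cc2)OC=C1 | intermediate
22 | chloro sulfide adduct of 21: 6-chloro-5-(phenylthio)tetrahydropyran-4-one (diastereomers at C5 and C6 of the pyranone) | O=C1C[C@@H](c2ccc(Oc3c(OC(C)=O)cc4c(c3OC(C)=O)C(=O)C[C@@H](c3ccc(OCc5ccccc5)cc3)O4)cc2)OC(Cl)C1Sc1ccccc1 | intermediate
23 | (S)-5,7-diacetoxy-2-[4-(benzyloxy)phenyl]-6-{4-[(S)-4-oxo-5-(phenylthio)-3,4-dihydro-2H-pyran-2-yl]phenoxy}chroman-4-one | O=C1C[C@@H](c2ccc(Oc3c(OC(C)=O)cc4c(c3OC(C)=O)C(=O)C[C@@H](c3ccc(OCc5ccccc5)cc3)O4)cc2)OC=C1Sc1ccccc1 | intermediate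
24 | (S)-5,7-diacetoxy-2-[4-(benzyloxy)phenyl]-6-{4-[(S)-4-oxo-5-(phenylsulfinyl)-3,4-dihydro-2H-pyran-2-yl]phenoxy}chroman-4-one (both sulfur epimers) | O=C1C[C@@H](c2ccc(Oc3c(OC(C)=O)cc4c(c3OC(C)=O)C(=O)C[C@@H](c3ccc(OCc5ccccc5)cc3)O4)cc2)OC=C1S(=O)c1ccccc1 | intermediate
25 | methyl acetoacetate | COC(=O)CC(C)=O | starting material
26 | methyl 3-(trimethylsilyloxy)but-2-enoate | COC(=O)C=C(C)O[Si](C)(C)C | intermediate
27 | 1-methoxy-1,3-bis(trimethylsilyloxy)buta-1,3-diene | C=C(O[Si](C)(C)C)C=C(OC)O[Si](C)(C)C | intermediate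
28 | cycloadduct of 24 and 27 (5-methoxy-4a-(phenylsulfinyl)-5,7-bis(trimethylsilyloxy)hexahydrochromen-4-one in unit 1; cis ring fusion, new centres not assigned) | O=C1C[C@@H](c2ccc(Oc3c(OC(C)=O)cc4c(c3OC(C)=O)C(=O)C[C@@H](c3ccc(OCc5ccccc5)cc3)O4)cc2)OC2CC(O[Si](C)(C)C)=CC(OC)(O[Si](C)(C)C)C12S(=O)c1ccccc1 | intermediate
29 | 5-methoxy-5,7-bis(trimethylsilyloxy)-2,3,5,8-tetrahydrochromen-4-one in unit 1 (after loss of PhSOH; C5 not assigned) | O=C1C[C@@H](c2ccc(Oc3c(OC(C)=O)cc4c(c3OC(C)=O)C(=O)C[C@@H](c3ccc(OCc5ccccc5)cc3)O4)cc2)OC2=C1C(OC)(O[Si](C)(C)C)C=C(O[Si](C)(C)C)C2 | intermediate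
30 | 5,7-bis(trimethylsilyl) ether of 31 in unit 1 | O=C1C[C@@H](c2ccc(Oc3c(OC(C)=O)cc4c(c3OC(C)=O)C(=O)C[C@@H](c3ccc(OCc5ccccc5)cc3)O4)cc2)Oc2cc(O[Si](C)(C)C)cc(O[Si](C)(C)C)c21 | intermediate
31 | (2S)-5,7-diacetoxy-2-[4-(benzyloxy)phenyl]-6-{4-[(2S)-5,7-dihydroxy-4-oxochroman-2-yl]phenoxy}chroman-4-one | O=C1C[C@@H](c2ccc(Oc3c(OC(C)=O)cc4c(c3OC(C)=O)C(=O)C[C@@H](c3ccc(OCc5ccccc5)cc3)O4)cc2)Oc2cc(O)cc(O)c21 | intermediate
32 | (2S)-5,7-diacetoxy-2-(4-hydroxyphenyl)-6-{4-[(2S)-5,7-dihydroxy-4-oxochroman-2-yl]phenoxy}chroman-4-one | O=C1C[C@@H](c2ccc(Oc3c(OC(C)=O)cc4c(c3OC(C)=O)C(=O)C[C@@H](c3ccc(O)cc3)O4)cc2)Oc2cc(O)cc(O)c21 | intermediate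
33 | (2S)-5,7-dihydroxy-2-(4-hydroxyphenyl)-6-{4-[(2S)-5,7-dihydroxy-4-oxochroman-2-yl]phenoxy}chroman-4-one (CNP0184214.1) | O=C1C[C@@H](c2ccc(Oc3c(O)cc4c(c3O)C(=O)C[C@@H](c3ccc(O)cc3)O4)cc2)Oc2cc(O)cc(O)c21 | target

**Step count and risks**

Total step count: 18. Longest linear sequence: 13 steps (steps 4–13 and 16–18, from 4-hydroxybenzaldehyde 8).

Steps most likely to fail:

1. Step 8. The push–pull C5=C6 bond of 7 may be too poor a 2π partner for the hindered, fully substituted ketene acetal terminus of 13. The diene would then be consumed by silyl transfer to the sulfoxide oxygen, or would add only in the conjugate sense, after which the pyranone opens by beta-elimination of O1 instead of ring A closing. Fallback (known chemistry; sets out from compound 1, comes back at compound 17): ring C of unit 2 is closed last by oxa-Michael addition and the ether is made by SNAr.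
   - Commercial 2',4',6'-trihydroxyacetophenone is bis-allylated (allyl bromide, K2CO3, acetone) to 2'-hydroxy-4',6'-bis(allyloxy)acetophenone F1.
   - Elbs persulfate oxidation (K2S2O8, aq. KOH; then dilute HCl, warm) introduces the hydroxyl para to the chelated phenol and gives 2',5'-dihydroxy-4',6'-bis(allyloxy)acetophenone F2.
   - The non-chelated 5'-hydroxyl displaces fluoride from 4-fluorobenzaldehyde (K2CO3, DMF, 90 °C) to give 5'-(4-formylphenoxy)-2'-hydroxy-4',6'-bis(allyloxy)acetophenone F3.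
   - The aldehyde is masked (ethylene glycol, TsOH, PhMe, Dean–Stark) as the dioxolane F4.
   - Claisen–Schmidt condensation of F4 with 1 (KOH, EtOH) gives the chalcone F5.
   - NaOAc in refluxing EtOH closes the racemic flavanone F6; the single free ortho-hydroxyl makes the closure regiospecific.
   - Preparative HPLC on a chiral phase gives the (S)-flavanone F7.
   - Pd(PPh3)4 with morpholine in THF removes both allyl groups and gives 17.

2. Step 16. The same annulation may stall on the larger substrate. Prolonged heating would then invite thermal decomposition of the sulfoxide, or a conjugate addition followed by opening of the pyranone ring. Fallback (known chemistry; sets out from compound 19, comes back at compound 31): rings C and A of unit 1 are made by chalcone formation and oxa-Michael closure, at the cost of stereocontrol at the new C2.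
   - Aldehyde 19 and commercial 2',4',6'-trihydroxyacetophenone are condensed under acidic Claisen–Schmidt conditions that spare aryl acetates (BF3·OEt2, dioxane, rt) to give the 2',4',6'-trihydroxychalcone F8.
   - F8 cyclises on warming in EtOH with a little AcOH to a mixture of 31 and its epimer at C2 of unit 1, F9.
   - The two diastereomers are separated by preparative HPLC.

3. Step 12. Electrophilic sulfur may attack an aromatic ring of the elaborated substrate in competition with the enol ether carbon, and the amine may start beta-elimination at either C2–O bond. Fallback (sets out from compound 21, comes back at compound 23): sulfur is brought in as a nucleophile instead of an electrophile.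
   - Amine-mediated alpha-iodination of the enone (I2, pyridine, CH2Cl2, rt) proceeds by conjugate addition of pyridine, leaves the arenes alone, and gives the 5-iodo-dihydropyranone F10.
   - C–S coupling with thiophenol under Pd2(dba)3/Xantphos catalysis (iPr2NEt, dioxane, 80 °C) then gives 23.

Further compounds
F1 | step 8 | 2'-hydroxy-4',6'-bis(allyloxy)acetophenone | CC(=O)c1c(O)cc(OCC=C)cc1OCC=C
F2 | step 8 | 2',5'-dihydroxy-4',6'-bis(allyloxy)acetophenone | CC(=O)c1c(O)cc(OCC=C)c(O)c1OCC=C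
F3 | step 8 | 5'-(4-formylphenoxy)-2'-hydroxy-4',6'-bis(allyloxy)acetophenone | CC(=O)c1c(O)cc(OCC=C)c(Oc2ccc(C=O)cc2)c1OCC=C
F4 | step 8 | 5'-[4-(1,3-dioxolan-2-yl)phenoxy]-2'-hydroxy-4',6'-bis(allyloxy)acetophenone | CC(=O)c1c(O)cc(OCC=C)c(Oc2ccc(C3OCCO3)cc2)c1OCC=C
F5 | step 8 | (E)-4-(benzyloxy)-3'-[4-(1,3-dioxolan-2-yl)phenoxy]-6'-hydroxy-2',4'-bis(allyloxy)chalcone | O=C(/C=C/c1ccc(OCc2ccccc2)cc1)c1c(O)cc(OCC=C)c(Oc2ccc(C3OCCO3)cc2)c1OCC=C
F6 | step 8 | racemic 2-[4-(benzyloxy)phenyl]-6-[4-(1,3-dioxolan-2-yl)phenoxy]-5,7-bis(allyloxy)chroman-4-one | O=C1CC(c2ccc(OCc3ccccc3)cc2)Oc2cc(OCC=C)c(Oc3ccc(C4OCCO4)cc3)c(OCC=C)c21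
F7 | step 8 | (S)-2-[4-(benzyloxy)phenyl]-6-[4-(1,3-dioxolan-2-yl)phenoxy]-5,7-bis(allyloxy)chroman-4-one | O=C1C[C@@H](c2ccc(OCc3ccccc3)cc2)Oc2cc(OCC=C)c(Oc3ccc(C4OCCO4)cc3)c(OCC=C)c21
F8 | step 16 | (E)-2',4',6'-trihydroxychalcone from 19 (unit 2 unchanged) | O=C(/C=C/c1ccc(Oc2c(OC(C)=O)cc3c(c2OC(C)=O)C(=O)C[C@@H](c2ccc(OCc4ccccc4)cc2)O3)cc1)c1c(O)cc(O)cc1O
F9 | step 16 | epimer of 31 with 2R configuration in unit 1 | O=C1C[C@H](c2ccc(Oc3c(OC(C)=O)cc4c(c3OC(C)=O)C(=O)C[C@@H](c3ccc(OCc5ccccc5)cc3)O4)cc2)Oc2cc(O)cc(O)c21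
F10 | step 12 | (S)-5,7-diacetoxy-2-[4-(benzyloxy)phenyl]-6-{4-[(S)-5-iodo-4-oxo-3,4-dihydro-2H-pyran-2-yl]phenoxy}chroman-4-one | O=C1C[C@@H](c2ccc(Oc3c(OC(C)=O)cc4c(c3OC(C)=O)C(=O)C[C@@H](c3ccc(OCc5ccccc5)cc3)O4)cc2)OC=C1I
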